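## The problem

The target 29 is a triester of quinic acid. Quinate numbering is used throughout: C1 is the quaternary carbinol, C7 its carboxyl carbon, and O3, O4, O5 are the three secondary oxygens. O3 and O5 carry (E)-caffeoyl groups, O4 a hemisuccinate, and O1 and the carboxyl are free.

There is only one ring and no fusion to negotiate. The difficulty is four stereocentres on that ring, with O1, O3 and O4 on one face and O5 and the carboxyl on the other. C1 and C4 lie on the constitutional mirror plane of the ring, so their configuration has meaning only relative to C3 and C5. A synthesis must therefore tell the C2–C3 arm from the C6–C5 arm early and fix C1 against C5 across the ring.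

Once C5 exists it can direct the neighbouring C4, and C4 can direct C3 through a cyclic intermediate. C1 is too remote to control C3 or C4, or to be controlled by them. The three secondary oxygens end up acylated differently, so O4 has to be distinguished from O3 within a cis-diol, and O5 from both.

The fragile parts are the caffeoyl esters: catechols that oxidise, E-alkenes that forbid hydrogenolysis, and esters on a cis/trans triol that migrate or hydrolyse under base. The closing steps therefore have to be acidic or neutral.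

The feature that opens the ring to a key step is the C3–C4 cis-diol standing trans to O5. A cis-1,2-diol beside an oxygenated carbon is what a ketyl–aldehyde coupling of a 1,6-dialdehyde delivers, so C3–C4 can be the ring-closing bond.

## Retrosynthesis

**Unmasking.** 29 is traced to the fully protected triester 27 through 28. The bonds cut are the two O–tert-butyl bonds, the O1–CH2OMe acetal bond and the four aryl O–acetyl bonds. Acid-labile masks are preferred to benzyl-type ones, which would need hydrogenolysis beside two cinnamate alkenes, and to base-labile ones, which would set the esters migrating. 27 has the same skeleton but no free acid, phenol or tertiary alcohol. The forward step must cleave alkyl–oxygen bonds and aryl acetates while three alkyl esters stay intact.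

**Caffeoyl esters.** The acyl–oxygen bonds at O3 and O5 of 27 are cut together, giving diol 23 and two molecules of diacetylcaffeic acid 25 (used as chloride 26, made from caffeic acid 24). Both go on at once because they are identical. The neighbouring option, putting the O4 ester on last, would leave a hydroxyl wedged between two cinnamates. 23 has lost both aromatic units. The forward acylation has to reach the axial O3 and outrun migration of the O4 ester.

**O4 ester and O5 silyl ether.** 23 goes back through silyl ether 22 to cis-diol 18 and mono-tert-butyl succinate 19 (as anhydride 20, delivered to stannylene acetal 21). The bond cut is O4–acyl. This is where the three oxygens are told apart: O5 has been a silyl ether since before the ring existed, and O3 and O4 differ as the axial and equatorial partners of a cis-diol. 18 carries no acyl group at all. The forward reaction must acylate the equatorial O4 only.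

**Ring.** 18 is cut at C3–C4 to the open-chain dialdehyde 16, through diolate 17. This cut removes the ring and two of the four stereocentres in one stroke. A cut at C4–C5 or C2–C3 (aldol type) would not produce the cis-diol, and closing C3=C4 as an alkene would need a separate dihydroxylation. 16 keeps only C1 and C5. The forward coupling has to give the cis-diol and place it trans to O5.

**Aldehydes.** 16 is taken back to aldehyde 14 (C3 still a terminal alkene, through ozonide 15), then to alcohol 13 and trityl ether 12. No skeletal bond is cut; the two formyl groups are revealed one after the other under neutral conditions because 16 is epimerisable at C5 and prone to β-elimination at C1. 12 is a stable, storable compound. The forward steps must not touch the silyl ether, the acetal or the ester.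

**Chain to lactone.** 12 comes from acid 11, and 11 (through carboxylate 9 and silyl ester 10) from γ-lactone 8 by reconnecting O5 to C7. The reconnection turns the 1,3-relationship of C1 and C5, which an open chain cannot control, into a cis/trans question on a five-membered ring. The forward opening must cap O5 before the hydroxy acid can reclose.

**Quaternary centre.** In 8 the C1–O1 bond and then the C1–C2 bond are cut, leading through hydroxy lactone 7 (enolate 6) and allyl lactone 5 (enolate 4) to trityl lactone 2 and allyl bromide 3. 2 comes from the chiral-pool lactone 1, which supplies C5. Allylation before hydroxylation is the only order that puts the allyl group cis and O1 trans to C4. Each forward enolate reaction must take its electrophile on the face away from the trityloxymethyl group.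

## Roads not taken

Alternative 1: The ring is cut across C1–C6 and C2–C3. In the forward sense buta-1,3-diene A3 adds to 2-(benzoyloxy)acrolein A2 under a chiral ammonium salt catalyst to give (S)-1-formylcyclohex-3-en-1-yl benzoate A1. This is a Diels–Alder reaction that makes the ring and C1 in one catalytic step; oxidation to the acid, lactonisation onto the alkene, elimination and dihydroxylation would then bring in O5, O3 and O4.
- Merits: two cheap achiral components; either enantiomer from the catalyst; the most dependable six-ring construction; the lactone relay forces O5 cis to the carboxyl.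
- Weak points: the only stereocentre of A1 is defined by a remote alkene, and its enantiopurity rests on one catalytic step with a gaseous, unactivated diene. Three oxygens still have to be installed stepwise. O5 emerges as a lactone oxygen that must be reopened before any acyl group is present. The benzoate on O1 must be exchanged, because it cannot be removed beside caffeates.
- Comparison: this road reaches a carbocycle sooner, and its ring-forming step is safer than a pinacol. Against that, the chosen plan creates two carbinol centres in the ring closure (step 10), has O5 already distinguished from O3 and O4 in 18, and takes its absolute configuration from enantiopure 1 instead of from a selectivity that might need upgrading. Overall length is similar.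

Alternative 2: The cut is C1–C2. The silyl ketene acetal of the 5,6-trans δ-lactone A5 would undergo an Ireland–Claisen ring contraction through a boat transition state to the cyclohexene acid A4, which is then dihydroxylated anti to its allylic silyl ether.
- Merits: concerted chirality transfer sets the quaternary C1 predictably; the ketene acetal geometry is fixed by the ring; A4 carries the protecting-group pattern wanted.
- Weak points: A5 needs two stereocentres of its own, one of which is consumed, and a synthesis at least as long as that of 14. The α-alkoxy lactone must be O-silylated cleanly. The boat transition state of a six-membered lactone is strained.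
- Comparison: in its last stereochemical step this road is better than the chosen one, because osmylation anti to an allylic oxygen is more reliable than a pinacol on a labile dialdehyde. The chosen plan sets against that a single step that closes the ring and makes both carbinols, and no sacrificial stereocentre. It also keeps an alkene of the A4 type in reserve (fallback to step 10).

Alternative 3: The cuts are the two aryl–vinyl bonds. Zerovalent palladium generated from Pd(OAc)2 would couple two molecules of 4-iodo-1,2-phenylene diacetate A8 with the bisacrylate A7 in a double Heck reaction to give the protected triester A6.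
- Merits: acryloyl groups are small, so the hindered axial O3 is esterified more easily than with a cinnamoyl chloride; E-geometry is inherent; no caffeoyl chloride is handled.
- Weak points: this is an endgame only. A7 contains the whole ring, all four stereocentres and the differentiated oxygens, and must itself come from a ring synthesis such as the present one. Both couplings must go to completion on one molecule, and the amine base and heat invite acyl migration.
- Comparison: for esterifying O3 this road is probably better than step 14 and could be grafted onto 23. The chosen plan sets against it one fewer metal-mediated step on a late intermediate and no statistical double coupling.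

Key step: step 10

## Route

Remark: carbons are numbered as in quinic acid in all compounds, including lactones (lactone C2 = C7, C3 = C1, C4 = C6, C5 = C5, exocyclic CH2 = C4) and open chains; 1, 3, 19 and 24 are taken to be purchasable.

Step 1
Reactants: 1 (R)-5-(hydroxymethyl)dihydrofuran-2(3H)-one
Product: 2 (R)-5-[(trityloxy)methyl]dihydrofuran-2(3H)-one
Conditions: Ph3CCl, pyridine, DMAP (cat.), CH2Cl2, rt
Reagents that add atoms: trityl chloride, ClC(c1ccccc1)(c1ccccc1)c1ccccc1
Why: Tritylation of a primary alcohol; C5 comes unchanged from the chiral pool, and the bulky trityloxymethyl group becomes the shielding element for the enolate reactions of steps 2 and 3.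

Step 2
Reactants: 2 (R)-5-[(trityloxy)methyl]dihydrofuran-2(3H)-one; 3 allyl bromide
Product: 5 (3S,5R)-3-(prop-2-en-1-yl)-5-[(trityloxy)methyl]dihydrofuran-2(3H)-one, via lithium enolate 4 (not isolated)
Conditions: LiN(i-Pr)2, THF, −78 °C; then 3, −78 to −40 °C
Reagents that add atoms: none
Why: Lactone enolate alkylation; the electrophile enters anti to the trityloxymethyl group to give the 3,5-trans lactone, but this configuration at C1 is provisional because C1 is planarised again in step 3.

Step 3
Reactants: 5 (3S,5R)-3-(prop-2-en-1-yl)-5-[(trityloxy)methyl]dihydrofuran-2(3H)-one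
Product: 7 (3S,5R)-3-hydroxy-3-(prop-2-en-1-yl)-5-[(trityloxy)methyl]dihydrofuran-2(3H)-one, via potassium enolate 6 (not isolated)
Conditions: KN(SiMe3)2, THF, −78 °C; then 2-(phenylsulfonyl)-3-phenyloxaziridine, −78 °C; aq. NH4Cl
Reagents that add atoms: 2-(phenylsulfonyl)-3-phenyloxaziridine (Davis reagent), O=S(=O)(c1ccccc1)N1OC1c1ccccc1
Why: Enolate hydroxylation with an N-sulfonyloxaziridine; oxygen is delivered to the enolate face anti to the trityloxymethyl group, so O1 ends trans and the allyl group cis to C4, which sets the quaternary C1 relative to C5; the potassium enolate avoids addition to the sulfonimine by-product.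

Step 4
Reactants: 7 (3S,5R)-3-hydroxy-3-(prop-2-en-1-yl)-5-[(trityloxy)methyl]dihydrofuran-2(3H)-one
Product: 8 (3S,5R)-3-(methoxymethoxy)-3-(prop-2-en-1-yl)-5-[(trityloxy)methyl]dihydrofuran-2(3H)-one
Conditions: MeOCH2Cl, i-Pr2NEt, Bu4NI (cat.), ClCH2CH2Cl, 60 °C
Reagents that add atoms: chloromethyl methyl ether, COCCl
Why: O-alkylation of a tertiary alcohol with a chloromethyl ether under iodide catalysis (acetal formation); the MOM group keeps O1 from forming a lactol with the C4 aldehyde later and falls to acid at the end.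

Step 5
Reactants: 8 (3S,5R)-3-(methoxymethoxy)-3-(prop-2-en-1-yl)-5-[(trityloxy)methyl]dihydrofuran-2(3H)-one
Product: 11 (2S,4R)-4-[(tert-butyldimethylsilyl)oxy]-2-(methoxymethoxy)-2-(prop-2-en-1-yl)-5-(trityloxy)pentanoic acid, via lithium hydroxy-carboxylate 9 (not isolated), via silyl ester 10 (not isolated)
Conditions: LiOH·H2O, THF/H2O, rt; evaporate; TBSCl, imidazole, DMAP (cat.), DMF, rt to 40 °C; then K2CO3, MeOH/THF/H2O, 0 °C; pH 4–5 work-up
Reagents that add atoms: lithium hydroxide, [Li+].[OH-]; tert-butyldimethylsilyl chloride, CC(C)(C)[Si](C)(C)Cl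
Why: Lactone saponification, silylation of alkoxide and carboxylate, then selective solvolysis of the labile silyl ester; the hydroxy acid is kept as its salt until O5 is capped, so it cannot reclose, and neither stereocentre is touched.

Step 6
Reactants: 11 (2S,4R)-4-[(tert-butyldimethylsilyl)oxy]-2-(methoxymethoxy)-2-(prop-2-en-1-yl)-5-(trityloxy)pentanoic acid
Product: 12 tert-butyl (2S,4R)-4-[(tert-butyldimethylsilyl)oxy]-2-(methoxymethoxy)-2-(prop-2-en-1-yl)-5-(trityloxy)pentanoate
Conditions: O-tert-butyl-N,N′-diisopropylisourea, CH2Cl2, rt to 40 °C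
Reagents that add atoms: O-tert-butyl-N,N′-diisopropylisourea, CC(C)NC(=NC(C)C)OC(C)(C)C
Why: Esterification by O-alkylation of the carboxylate with a protonated isourea; the tert-butyl group is transferred to oxygen, so the crowded acyl carbon does not matter, and the neutral medium spares trityl, MOM and silyl groups.

Step 7
Reactants: 12 tert-butyl (2S,4R)-4-[(tert-butyldimethylsilyl)oxy]-2-(methoxymethoxy)-2-(prop-2-en-1-yl)-5-(trityloxy)pentanoate
Product: 13 tert-butyl (2S,4R)-4-[(tert-butyldimethylsilyl)oxy]-5-hydroxy-2-(methoxymethoxy)-2-(prop-2-en-1-yl)pentanoate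
Conditions: camphor-10-sulfonic acid (0.1 equiv), MeOH/CH2Cl2, 0 °C; Et3N quench
Reagents that add atoms: none
Why: Acid-catalysed solvolysis of a trityl ether through the trityl cation, the most acid-labile group present; the hindered secondary silyl ether, the MOM acetal and the tert-butyl ester should persist at 0 °C.

Step 8
Reactants: 13 tert-butyl (2S,4R)-4-[(tert-butyldimethylsilyl)oxy]-5-hydroxy-2-(methoxymethoxy)-2-(prop-2-en-1-yl)pentanoate
Product: 14 tert-butyl (2S,4R)-4-[(tert-butyldimethylsilyl)oxy]-2-(methoxymethoxy)-5-oxo-2-(prop-2-en-1-yl)pentanoate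
Conditions: Dess–Martin periodinane, pyridine, CH2Cl2, 0 °C to rt
Reagents that add atoms: none
Why: Dess–Martin oxidation of a primary alcohol; the buffered, non-basic medium should leave the α-silyloxy aldehyde configurationally intact at C5.

Step 9
Reactants: 14 tert-butyl (2S,4R)-4-[(tert-butyldimethylsilyl)oxy]-2-(methoxymethoxy)-5-oxo-2-(prop-2-en-1-yl)pentanoate
Product: 16 tert-butyl (2R,4R)-4-[(tert-butyldimethylsilyl)oxy]-2-(methoxymethoxy)-5-oxo-2-(2-oxoethyl)pentanoate, via ozonide 15 (not isolated)
Conditions: O3, CH2Cl2, −78 °C; then PPh3, −78 °C to rt; short silica plug, used at once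
Reagents that add atoms: ozone, [O-][O+]=O
Why: Ozonolysis of the terminal alkene with reductive work-up (Criegee mechanism); the existing aldehyde, silyl ether, acetal and ester are inert, and the neutral work-up avoids β-elimination at C1 and epimerisation at C5 (the descriptor at C1 changes from S to R only because the priorities change).

Step 10
Reactants: 16 tert-butyl (2R,4R)-4-[(tert-butyldimethylsilyl)oxy]-2-(methoxymethoxy)-5-oxo-2-(2-oxoethyl)pentanoate
Product: 18 tert-butyl 5-O-(tert-butyldimethylsilyl)-1-O-(methoxymethyl)quinate (1-OMOM and 3-OH and 4-OH on one face; 5-OTBS and ester on the other), via samarium diolate 17 (not isolated)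
Conditions: SmI2 (0.1 M in THF, 3 equiv), t-BuOH (3 equiv), THF, −78 °C to rt; aq. NaHCO3
Reagents that add atoms: none
Why: SmI2 (divalent samarium) transfers one electron to a formyl group of 16 to give a ketyl, which adds to the second, samarium-bound formyl group; a second electron transfer leaves the trivalent samarium diolate 17, and hydrolysis gives 18 (intramolecular pinacol coupling). The closest known reaction type is the SmI2 pinacol cyclisation of α-alkoxy 1,6-dialdehydes to cis-cyclohexane-1,2-diols that stand trans to the neighbouring alkoxy group. The one ring is closed by forming C3–C4 in a 6-exo-trig attack of the ketyl carbon on the carbonyl carbon, inside a chelate in which samarium bridges both oxygens. That bridge controls C3 relative to C4, since both C–O bonds must point to the same side, hence the cis-diol. C4 is controlled by C5: the samarium-bearing oxygen at C4 avoids the bulky, poorly coordinating silyloxy group for steric and dipolar reasons, so O4 forms trans to O5. C1 is 1,3 to both C3 and C5 and is expected only to favour cyclisation through its geminal substitution. The step needs chemoselectivity for the two aldehydes over the ester and the oxygenated C1; the hindered tert-butyl ester and the C1–O bond are not reduced by SmI2 in THF at low temperature without strongly donating additives, and tert-butanol protonates the diolate as it forms.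

Step 11
Reactants: 18 tert-butyl 5-O-(tert-butyldimethylsilyl)-1-O-(methoxymethyl)quinate; 19 4-tert-butoxy-4-oxobutanoic acid
Product: 22 tert-butyl 4-O-(4-tert-butoxy-4-oxobutanoyl)-5-O-(tert-butyldimethylsilyl)-1-O-(methoxymethyl)quinate, via 4-tert-butoxy-4-oxobutanoic anhydride 20 (not isolated), via dibutylstannylene acetal 21 (not isolated)
Conditions: 19, N,N′-dicyclohexylcarbodiimide (0.5 equiv per acid), CH2Cl2, 0 °C to rt, filter; separately 18, Bu2SnO, toluene, reflux, Dean–Stark; then combine, toluene/CH2Cl2, 0 °C to rt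
Reagents that add atoms: none
Why: Regioselective acylation of a cis-diol through its dibutylstannylene acetal, which activates the equatorial oxygen (O4) and leaves the axial O3 free; the symmetric anhydride is used because the acid chloride of a tert-butyl hemisuccinate can collapse to succinic anhydride.

Step 12
Reactants: 22 tert-butyl 4-O-(4-tert-butoxy-4-oxobutanoyl)-5-O-(tert-butyldimethylsilyl)-1-O-(methoxymethyl)quinate
Product: 23 tert-butyl 4-O-(4-tert-butoxy-4-oxobutanoyl)-1-O-(methoxymethyl)quinate
Conditions: HF·pyridine, pyridine, THF, 0 °C to rt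
Reagents that add atoms: none
Why: Fluoride-induced desilylation in a buffered, weakly acidic medium; basic fluoride is avoided because it would let the O4 ester migrate to O3 or O5, while MOM and the tert-butyl esters are stable.

Step 13
Reactants: 24 caffeic acid
Product: 25 (E)-3-[3,4-bis(acetyloxy)phenyl]prop-2-enoic acid
Conditions: Ac2O, pyridine, DMAP (cat.), 0 °C to rt; then H2O; 1 M HCl work-up
Reagents that add atoms: acetic anhydride, CC(=O)OC(C)=O
Why: Acetylation of both phenols; any mixed anhydride at the carboxyl group is hydrolysed on aqueous work-up, and the E-alkene is untouched.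

Step 14
Reactants: 23 tert-butyl 4-O-(4-tert-butoxy-4-oxobutanoyl)-1-O-(methoxymethyl)quinate; 25 (E)-3-[3,4-bis(acetyloxy)phenyl]prop-2-enoic acid
Product: 27 tert-butyl 3,5-bis-O-[(E)-3,4-diacetoxycinnamoyl]-4-O-(4-tert-butoxy-4-oxobutanoyl)-1-O-(methoxymethyl)quinate, via diacetylcaffeoyl chloride 26 (not isolated)
Conditions: 25 (3 equiv), (COCl)2, DMF (cat.), CH2Cl2, 0 °C to rt, evaporate; then 23, pyridine, DMAP, CH2Cl2, 0 °C to rt
Reagents that add atoms: none
Why: Acylation of two secondary alcohols with an acid chloride under nucleophilic catalysis by DMAP; the acetyl-masked catechols cannot self-acylate or oxidise, the E-geometry is carried through, and the excess of chloride is meant to make acylation faster than migration of the O4 ester.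

Step 15
Reactants: 27 tert-butyl 3,5-bis-O-[(E)-3,4-diacetoxycinnamoyl]-4-O-(4-tert-butoxy-4-oxobutanoyl)-1-O-(methoxymethyl)quinate
Product: 29 3,5-di-O-[(E)-caffeoyl]-4-O-(3-carboxypropanoyl)quinic acid (CNP0133919.1), via tetraacetate triacid 28 (not isolated)
Conditions: CF3CO2H/CH2Cl2/H2O (10:10:1), 0 °C to rt; evaporate; then 1 M aq. HCl/THF, rt, argon, dark
Reagents that add atoms: none
Why: Acidolysis of the two tert-butyl esters and of the MOM acetal, then acid-catalysed hydrolysis of the four aryl acetates, which are far more labile than the alkyl cinnamate and succinate esters; the medium stays acidic so acyl migration is suppressed, and formaldehyde from the MOM group is evaporated before the electron-rich catechols are unmasked.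

## Compound list

1 | (R)-5-(hydroxymethyl)dihydrofuran-2(3H)-one | O=C1CC[C@H](CO)O1 | starting material
2 | (R)-5-[(trityloxy)methyl]dihydrofuran-2(3H)-one | O=C1CC[C@H](COC(c2ccccc2)(c2ccccc2)c2ccccc2)O1 | intermediate
3 | allyl bromide (3-bromoprop-1-ene) | C=CCBr | starting material
4 | lithium enolate of 2, lithium (R)-5-[(trityloxy)methyl]-4,5-dihydrofuran-2-olate | [Li]OC1=CC[C@H](COC(c2ccccc2)(c2ccccc2)c2ccccc2)O1 | intermediate
5 | (3S,5R)-3-(prop-2-en-1-yl)-5-[(trityloxy)methyl]dihydrofuran-2(3H)-one (3,5-trans) | O=C1[C@@H](CC=C)C[C@H](COC(c2ccccc2)(c2ccccc2)c2ccccc2)O1 | intermediate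
6 | potassium enolate of 5, potassium (R)-3-(prop-2-en-1-yl)-5-[(trityloxy)methyl]-4,5-dihydrofuran-2-olate | [K]OC1=C(CC=C)C[C@H](COC(c2ccccc2)(c2ccccc2)c2ccccc2)O1 | intermediate
7 | (3S,5R)-3-hydroxy-3-(prop-2-en-1-yl)-5-[(trityloxy)methyl]dihydrofuran-2(3H)-one (hydroxyl trans to the trityloxymethyl group) | O=C1[C@](O)(CC=C)C[C@H](COC(c2ccccc2)(c2ccccc2)c2ccccc2)O1 | intermediate
8 | (3S,5R)-3-(methoxymethoxy)-3-(prop-2-en-1-yl)-5-[(trityloxy)methyl]dihydrofuran-2(3H)-one | O=C1[C@](OCOC)(CC=C)C[C@H](COC(c2ccccc2)(c2ccccc2)c2ccccc2)O1 | intermediate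
9 | lithium (2S,4R)-4-hydroxy-2-(methoxymethoxy)-2-(prop-2-en-1-yl)-5-(trityloxy)pentanoate | c1ccc(cc1)C(c1ccccc1)(c1ccccc1)OC[C@H](O)C[C@](OCOC)(C(=O)[O-])CC=C.[Li+] | intermediate
10 | tert-butyldimethylsilyl (2S,4R)-4-[(tert-butyldimethylsilyl)oxy]-2-(methoxymethoxy)-2-(prop-2-en-1-yl)-5-(trityloxy)pentanoate | c1ccc(cc1)C(c1ccccc1)(c1ccccc1)OC[C@H](O[Si](C)(C)C(C)(C)C)C[C@](OCOC)(C(=O)O[Si](C)(C)C(C)(C)C)CC=C | intermediate
11 | (2S,4R)-4-[(tert-butyldimethylsilyl)oxy]-2-(methoxymethoxy)-2-(prop-2-en-1-yl)-5-(trityloxy)pentanoic acid | c1ccc(cc1)C(c1ccccc1)(c1ccccc1)OC[C@H](O[Si](C)(C)C(C)(C)C)C[C@](OCOC)(C(=O)O)CC=C | intermediate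
12 | tert-butyl (2S,4R)-4-[(tert-butyldimethylsilyl)oxy]-2-(methoxymethoxy)-2-(prop-2-en-1-yl)-5-(trityloxy)pentanoate | c1ccc(cc1)C(c1ccccc1)(c1ccccc1)OC[C@H](O[Si](C)(C)C(C)(C)C)C[C@](OCOC)(C(=O)OC(C)(C)C)CC=C | intermediate
13 | tert-butyl (2S,4R)-4-[(tert-butyldimethylsilyl)oxy]-5-hydroxy-2-(methoxymethoxy)-2-(prop-2-en-1-yl)pentanoate | OC[C@H](O[Si](C)(C)C(C)(C)C)C[C@](OCOC)(C(=O)OC(C)(C)C)CC=C | intermediate
14 | tert-butyl (2S,4R)-4-[(tert-butyldimethylsilyl)oxy]-2-(methoxymethoxy)-5-oxo-2-(prop-2-en-1-yl)pentanoate | O=C[C@H](O[Si](C)(C)C(C)(C)C)C[C@](OCOC)(C(=O)OC(C)(C)C)CC=C | intermediate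
15 | tert-butyl (2R,4R)-4-[(tert-butyldimethylsilyl)oxy]-2-(methoxymethoxy)-5-oxo-2-[(1,2,4-trioxolan-3-yl)methyl]pentanoate (ozonide, both epimers at the trioxolane carbon) | O=C[C@H](O[Si](C)(C)C(C)(C)C)C[C@](OCOC)(C(=O)OC(C)(C)C)CC1OCOO1 | intermediate
16 | tert-butyl (2R,4R)-4-[(tert-butyldimethylsilyl)oxy]-2-(methoxymethoxy)-5-oxo-2-(2-oxoethyl)pentanoate | O=C[C@H](O[Si](C)(C)C(C)(C)C)C[C@](OCOC)(C(=O)OC(C)(C)C)CC=O | intermediate
17 | bis(diiodosamarium) 3,4-diolate of 18 (trivalent samarium on O3 and O4) | I[Sm](I)O[C@H]1[C@H](O[Si](C)(C)C(C)(C)C)C[C@](OCOC)(C(=O)OC(C)(C)C)C[C@H]1O[Sm](I)I | intermediate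
18 | tert-butyl 5-O-(tert-butyldimethylsilyl)-1-O-(methoxymethyl)quinate (1-OMOM, 3-OH, 4-OH on one face; 5-OTBS and ester on the other) | O[C@H]1[C@H](O[Si](C)(C)C(C)(C)C)C[C@](OCOC)(C(=O)OC(C)(C)C)C[C@H]1O | intermediate
19 | 4-tert-butoxy-4-oxobutanoic acid (mono-tert-butyl succinate) | CC(C)(C)OC(=O)CCC(=O)O | starting material
20 | 4-tert-butoxy-4-oxobutanoic anhydride | CC(C)(C)OC(=O)CCC(=O)OC(=O)CCC(=O)OC(C)(C)C | intermediate
21 | 3,4-O-(dibutylstannylene) acetal of 18 | CCCC[Sn]1(CCCC)O[C@H]2[C@H](O[Si](C)(C)C(C)(C)C)C[C@](OCOC)(C(=O)OC(C)(C)C)C[C@H]2O1 | intermediate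
22 | tert-butyl 4-O-(4-tert-butoxy-4-oxobutanoyl)-5-O-(tert-butyldimethylsilyl)-1-O-(methoxymethyl)quinate | CC(C)(C)OC(=O)CCC(=O)O[C@H]1[C@H](O[Si](C)(C)C(C)(C)C)C[C@](OCOC)(C(=O)OC(C)(C)C)C[C@H]1O | intermediate
23 | tert-butyl 4-O-(4-tert-butoxy-4-oxobutanoyl)-1-O-(methoxymethyl)quinate | CC(C)(C)OC(=O)CCC(=O)O[C@H]1[C@H](O)C[C@](OCOC)(C(=O)OC(C)(C)C)C[C@H]1O | intermediate
24 | caffeic acid, (E)-3-(3,4-dihydroxyphenyl)prop-2-enoic acid | OC(=O)/C=C/c1ccc(O)c(O)c1 | starting material
25 | (E)-3-[3,4-bis(acetyloxy)phenyl]prop-2-enoic acid | CC(=O)Oc1ccc(/C=C/C(=O)O)cc1OC(C)=O | intermediate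
26 | (E)-3-[3,4-bis(acetyloxy)phenyl]prop-2-enoyl chloride | CC(=O)Oc1ccc(/C=C/C(Cl)=O)cc1OC(C)=O | intermediate
27 | tert-butyl 3,5-bis-O-[(E)-3,4-diacetoxycinnamoyl]-4-O-(4-tert-butoxy-4-oxobutanoyl)-1-O-(methoxymethyl)quinate | CC(C)(C)OC(=O)CCC(=O)O[C@H]1[C@H](OC(=O)/C=C/c2ccc(OC(C)=O)c(OC(C)=O)c2)C[C@](OCOC)(C(=O)OC(C)(C)C)C[C@H]1OC(=O)/C=C/c1ccc(OC(C)=O)c(OC(C)=O)c1 | intermediate
28 | 3,5-bis-O-[(E)-3,4-diacetoxycinnamoyl]-4-O-(3-carboxypropanoyl)quinic acid | OC(=O)CCC(=O)O[C@H]1[C@H](OC(=O)/C=C/c2ccc(OC(C)=O)c(OC(C)=O)c2)C[C@](O)(C(=O)O)C[C@H]1OC(=O)/C=C/c1ccc(OC(C)=O)c(OC(C)=O)c1 | intermediate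
29 | 3,5-di-O-[(E)-caffeoyl]-4-O-(3-carboxypropanoyl)quinic acid (CNP0133919.1) | O=C(O)CCC(=O)O[C@H]1[C@H](OC(=O)/C=C/c2ccc(O)c(O)c2)C[C@](O)(C(=O)O)C[C@H]1OC(=O)/C=C/c1ccc(O)c(O)c1 | target

## Step count and risk

Total step count: 15. Longest linear sequence: 14 steps (steps 1–12, 14 and 15, from 1 to 29); step 13 is a one-step side branch.

**Step 10 (key step).** The likely failures are:
- loss of facial control, giving closure syn to O5 or a trans-diol if the samarium bridge is loosened;
- over-reduction at C3 followed by β-elimination of the C1 methoxymethoxy group;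
- plain reduction of the formyl groups;
- epimerisation at C5 of the dialdehyde before it cyclises.

The fallback closes the same C3–C4 bond as an alkene and sets out from aldehyde 14. Wittig methylenation (Ph3P=CH2, THF, −78 °C) should give tert-butyl (2S,4R)-4-[(tert-butyldimethylsilyl)oxy]-2-(methoxymethoxy)-2-(prop-2-en-1-yl)hex-5-enoate F1. Ring-closing metathesis with the second-generation Grubbs catalyst (H2IMes)(PCy3)Cl2Ru=CHPh should then give tert-butyl (1S,5R)-5-[(tert-butyldimethylsilyl)oxy]-1-(methoxymethoxy)cyclohex-3-ene-1-carboxylate F2. Catalytic OsO4 with N-methylmorpholine N-oxide dihydroxylates the alkene on the face anti to the allylic silyloxy group and returns to the route at 18.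

**Step 5.** The danger is relactonisation: the silyl ester or the free hydroxy acid may reclose, helped by the geminal substitution at C1, faster than the hindered O5 is silylated. The fallback opens the lactone by reduction and sets out from 8. LiBH4 (THF/MeOH) gives (2S,4R)-2-(methoxymethoxy)-2-(prop-2-en-1-yl)-5-(trityloxy)pentane-1,4-diol F3, which cannot reclose. TBSCl/imidazole gives (2S,4R)-1,4-bis[(tert-butyldimethylsilyl)oxy]-2-(methoxymethoxy)-2-(prop-2-en-1-yl)-5-(trityloxy)pentane F4. Pyridine-buffered HF·pyridine frees the primary hydroxyl to give (2S,4R)-4-[(tert-butyldimethylsilyl)oxy]-2-(methoxymethoxy)-2-(prop-2-en-1-yl)-5-(trityloxy)pentan-1-ol F5. TEMPO/PhI(OAc)2 in aqueous MeCN oxidises it to the acid and rejoins the route at 11.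

**Step 11.** The danger is poor discrimination between O4 and O3, or drift of the new ester from O4 to O3, because the equatorial O4 sits beside the bulky silyl ether and the anhydride is a modest electrophile. The fallback fixes the position by the stereoelectronics of ortho ester opening and sets out from 18.
- 2-Chloro-1,1,1-trimethoxyethane with catalytic camphor-10-sulfonic acid gives tert-butyl 3,4-O-(2-chloro-1-methoxyethylidene)-5-O-(tert-butyldimethylsilyl)-1-O-(methoxymethyl)quinate F6.
- Dilute aqueous acetic acid opens it to the axial ester, tert-butyl 3-O-(chloroacetyl)-5-O-(tert-butyldimethylsilyl)-1-O-(methoxymethyl)quinate F7.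
- Steglich esterification of the free O4 with 19 (1-ethyl-3-(3-dimethylaminopropyl)carbodiimide hydrochloride, DMAP) gives tert-butyl 4-O-(4-tert-butoxy-4-oxobutanoyl)-3-O-(chloroacetyl)-5-O-(tert-butyldimethylsilyl)-1-O-(methoxymethyl)quinate F8.
- Thiourea with NaHCO3 in ethanol removes the chloroacetate and returns to the route at 22.

**Step 14.** The danger is migration of the succinate from O4 to a free neighbour under pyridine/DMAP before both hydroxyls are acylated, and incomplete acylation of the axial O3. The fallback never has two free hydroxyls beside the O4 ester and sets out from 22. Acylation of its only free hydroxyl with 26 gives tert-butyl 3-O-[(E)-3,4-diacetoxycinnamoyl]-4-O-(4-tert-butoxy-4-oxobutanoyl)-5-O-(tert-butyldimethylsilyl)-1-O-(methoxymethyl)quinate F9. HF·pyridine gives tert-butyl 3-O-[(E)-3,4-diacetoxycinnamoyl]-4-O-(4-tert-butoxy-4-oxobutanoyl)-1-O-(methoxymethyl)quinate F10. A second acylation with 26 at O5 returns to the route at 27.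

**Step 15.** The danger is that acetate hydrolysis is slow enough for caffeoyl or succinyl esters to hydrolyse or migrate in the aqueous acid, and that the freed catechols oxidise. The fallback masks the phenols as silyl ethers, which are removed by fluoride without water or base, and sets out from 24 and 23.
- TBSCl/imidazole converts 24 into tert-butyldimethylsilyl (E)-3-{3,4-bis[(tert-butyldimethylsilyl)oxy]phenyl}prop-2-enoate F11.
- Aqueous acetic acid cleaves its silyl ester to (E)-3-{3,4-bis[(tert-butyldimethylsilyl)oxy]phenyl}prop-2-enoic acid F12.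
- Steglich esterification of 23 with this acid gives tert-butyl 3,5-bis-O-[(E)-3,4-bis(tert-butyldimethylsilyloxy)cinnamoyl]-4-O-(4-tert-butoxy-4-oxobutanoyl)-1-O-(methoxymethyl)quinate F13.
- CF3CO2H/CH2Cl2/H2O removes the tert-butyl and MOM groups while the aryl silyl ethers survive, giving 3,5-bis-O-[(E)-3,4-bis(tert-butyldimethylsilyloxy)cinnamoyl]-4-O-(3-carboxypropanoyl)quinic acid F14.
- Et3N·3HF in THF removes the four silyl groups and arrives at 29.

## Further compounds

F1 | step 10 | tert-butyl (2S,4R)-4-[(tert-butyldimethylsilyl)oxy]-2-(methoxymethoxy)-2-(prop-2-en-1-yl)hex-5-enoate | C=C[C@H](O[Si](C)(C)C(C)(C)C)C[C@](OCOC)(C(=O)OC(C)(C)C)CC=C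
F2 | step 10 | tert-butyl (1S,5R)-5-[(tert-butyldimethylsilyl)oxy]-1-(methoxymethoxy)cyclohex-3-ene-1-carboxylate | C1=C[C@H](O[Si](C)(C)C(C)(C)C)C[C@](OCOC)(C(=O)OC(C)(C)C)C1
F3 | step 5 | (2S,4R)-2-(methoxymethoxy)-2-(prop-2-en-1-yl)-5-(trityloxy)pentane-1,4-diol | c1ccc(cc1)C(c1ccccc1)(c1ccccc1)OC[C@H](O)C[C@](OCOC)(CO)CC=C
F4 | step 5 | (2S,4R)-1,4-bis[(tert-butyldimethylsilyl)oxy]-2-(methoxymethoxy)-2-(prop-2-en-1-yl)-5-(trityloxy)pentane | c1ccc(cc1)C(c1ccccc1)(c1ccccc1)OC[C@H](O[Si](C)(C)C(C)(C)C)C[C@](OCOC)(CO[Si](C)(C)C(C)(C)C)CC=C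
F5 | step 5 | (2S,4R)-4-[(tert-butyldimethylsilyl)oxy]-2-(methoxymethoxy)-2-(prop-2-en-1-yl)-5-(trityloxy)pentan-1-ol | c1ccc(cc1)C(c1ccccc1)(c1ccccc1)OC[C@H](O[Si](C)(C)C(C)(C)C)C[C@](OCOC)(CO)CC=C
F6 | step 11 | tert-butyl 3,4-O-(2-chloro-1-methoxyethylidene)-5-O-(tert-butyldimethylsilyl)-1-O-(methoxymethyl)quinate | COC1(CCl)O[C@H]2[C@H](O[Si](C)(C)C(C)(C)C)C[C@](OCOC)(C(=O)OC(C)(C)C)C[C@H]2O1
F7 | step 11 | tert-butyl 3-O-(chloroacetyl)-5-O-(tert-butyldimethylsilyl)-1-O-(methoxymethyl)quinate | O[C@H]1[C@H](O[Si](C)(C)C(C)(C)C)C[C@](OCOC)(C(=O)OC(C)(C)C)C[C@H]1OC(=O)CCl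
F8 | step 11 | tert-butyl 4-O-(4-tert-butoxy-4-oxobutanoyl)-3-O-(chloroacetyl)-5-O-(tert-butyldimethylsilyl)-1-O-(methoxymethyl)quinate | CC(C)(C)OC(=O)CCC(=O)O[C@H]1[C@H](O[Si](C)(C)C(C)(C)C)C[C@](OCOC)(C(=O)OC(C)(C)C)C[C@H]1OC(=O)CCl
F9 | step 14 | tert-butyl 3-O-[(E)-3,4-diacetoxycinnamoyl]-4-O-(4-tert-butoxy-4-oxobutanoyl)-5-O-(tert-butyldimethylsilyl)-1-O-(methoxymethyl)quinate | CC(C)(C)OC(=O)CCC(=O)O[C@H]1[C@H](O[Si](C)(C)C(C)(C)C)C[C@](OCOC)(C(=O)OC(C)(C)C)C[C@H]1OC(=O)/C=C/c1ccc(OC(C)=O)c(OC(C)=O)c1
F10 | step 14 | tert-butyl 3-O-[(E)-3,4-diacetoxycinnamoyl]-4-O-(4-tert-butoxy-4-oxobutanoyl)-1-O-(methoxymethyl)quinate | CC(C)(C)OC(=O)CCC(=O)O[C@H]1[C@H](O)C[C@](OCOC)(C(=O)OC(C)(C)C)C[C@H]1OC(=O)/C=C/c1ccc(OC(C)=O)c(OC(C)=O)c1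
F11 | step 15 | tert-butyldimethylsilyl (E)-3-{3,4-bis[(tert-butyldimethylsilyl)oxy]phenyl}prop-2-enoate | CC(C)(C)[Si](C)(C)OC(=O)/C=C/c1ccc(O[Si](C)(C)C(C)(C)C)c(O[Si](C)(C)C(C)(C)C)c1
F12 | step 15 | (E)-3-{3,4-bis[(tert-butyldimethylsilyl)oxy]phenyl}prop-2-enoic acid | OC(=O)/C=C/c1ccc(O[Si](C)(C)C(C)(C)C)c(O[Si](C)(C)C(C)(C)C)c1
F13 | step 15 | tert-butyl 3,5-bis-O-[(E)-3,4-bis(tert-butyldimethylsilyloxy)cinnamoyl]-4-O-(4-tert-butoxy-4-oxobutanoyl)-1-O-(methoxymethyl)quinate | CC(C)(C)OC(=O)CCC(=O)O[C@H]1[C@H](OC(=O)/C=C/c2ccc(O[Si](C)(C)C(C)(C)C)c(O[Si](C)(C)C(C)(C)C)c2)C[C@](OCOC)(C(=O)OC(C)(C)C)C[C@H]1OC(=O)/C=C/c1ccc(O[Si](C)(C)C(C)(C)C)c(O[Si](C)(C)C(C)(C)C)c1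
F14 | step 15 | 3,5-bis-O-[(E)-3,4-bis(tert-butyldimethylsilyloxy)cinnamoyl]-4-O-(3-carboxypropanoyl)quinic acid | OC(=O)CCC(=O)O[C@H]1[C@H](OC(=O)/C=C/c2ccc(O[Si](C)(C)C(C)(C)C)c(O[Si](C)(C)C(C)(C)C)c2)C[C@](O)(C(=O)O)C[C@H]1OC(=O)/C=C/c1ccc(O[Si](C)(C)C(C)(C)C)c(O[Si](C)(C)C(C)(C)C)c1
A1 | alternative 1 | (S)-1-formylcyclohex-3-en-1-yl benzoate | C1=CC[C@](OC(=O)c2ccccc2)(C=O)CC1
A2 | alternative 1 | 2-(benzoyloxy)acrolein | C=C(C=O)OC(=O)c1ccccc1
A3 | alternative 1 | buta-1,3-diene | C=CC=C
A4 | alternative 2 | (1S,5R)-5-[(tert-butyldimethylsilyl)oxy]-1-(methoxymethoxy)cyclohex-3-ene-1-carboxylic acid (carboxyl cis to O5) | C1=C[C@H](O[Si](C)(C)C(C)(C)C)C[C@](OCOC)(C(=O)O)C1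
A5 | alternative 2 | (5R,6S)-5-[(tert-butyldimethylsilyl)oxy]-6-ethenyl-3-(methoxymethoxy)oxan-2-one (5,6-trans; either epimer at C3) | C=C[C@@H]1OC(=O)C(OCOC)C[C@H]1O[Si](C)(C)C(C)(C)C
A6 | alternative 3 | 4-methoxybenzyl 3,5-bis-O-[(E)-3,4-diacetoxycinnamoyl]-4-O-(4-tert-butoxy-4-oxobutanoyl)quinate | CC(C)(C)OC(=O)CCC(=O)O[C@H]1[C@H](OC(=O)/C=C/c2ccc(OC(C)=O)c(OC(C)=O)c2)C[C@](O)(C(=O)OCc2ccc(OC)cc2)C[C@H]1OC(=O)/C=C/c1ccc(OC(C)=O)c(OC(C)=O)c1
A7 | alternative 3 | 4-methoxybenzyl 3,5-bis-O-acryloyl-4-O-(4-tert-butoxy-4-oxobutanoyl)quinate | CC(C)(C)OC(=O)CCC(=O)O[C@H]1[C@H](OC(=O)C=C)C[C@](O)(C(=O)OCc2ccc(OC)cc2)C[C@H]1OC(=O)C=C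
A8 | alternative 3 | 4-iodo-1,2-phenylene diacetate | CC(=O)Oc1ccc(I)cc1OC(C)=O
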